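I decide to set the polymerisation aside and keep one balance, that of the isomer of the product, which forms from monomer in chains in a reversible first-order step with forward constant k and return constant k′. I count the idle complex with the chains, as the readings do.

all flasks: initiator 100 mM
- birch: free monomer 1 M; impurity 50 mM; run made earlier
- alder: free monomer 0.67 M; impurity 50 mM; run made earlier
- cedar: free monomer 1.5 M; impurity 50 mM; run made earlier
- larch: free monomer 1 M; impurity 100 mM; run made earlier
- grey: free monomer 1.0 M; impurity 50 mM; everything together in a closed stirred flask, run for 3.0 d; time 3.0 d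
- blue: free monomer 1.0 M; impurity 50 mM; a single well-mixed tank run continuously and read at steady state, 9.00 d in it on average
- teal: free monomer 1.0 M; impurity 50 mM; a single well-mixed tank run continuously and read at steady state, 3.0 d in it on average
- red: free monomer 1.0 M; impurity 50 mM; a tube with plug flow, the mixed feed as stated, residence time 3.0 d; time 3.0 d

| run | time / d | monomer in chains / % | isomer of the product / % | free monomer / % |
|---|---|---|---|---|
| birch | 0.417 | 6.2 | 2.1 | 90.8 |
| birch | 0.833 | 8.0 | 5.5 | 87.5 |
| birch | 1.25 | 7.9 | 8.4 | 83.9 |
| birch | 1.67 | 8.4 | 10.2 | 80.4 |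
| birch | 2.00 | 8.8 | 12.5 | 79.2 |
| birch | 2.50 | 9.5 | 14.8 | 76.0 |
| birch | 3.00 | 9.1 | 17.7 | 73.5 |
| alder | 0.125 | 6.6 | 0.2 | 92.8 |
| alder | 0.333 | 5.6 | 2.2 | 91.8 |
| alder | 0.625 | 5.5 | 4.0 | 91.7 |
| alder | 1.04 | 4.9 | 5.3 | 90.9 |
| alder | 1.67 | 3.7 | 7.5 | 89.6 |
| alder | 2.08 | 3.9 | 7.2 | 88.6 |
| alder | 2.50 | 3.7 | 8.2 | 88.4 |
| cedar | 0.125 | 4.8 | 0.2 | 94.9 |
| cedar | 0.333 | 6.7 | 1.8 | 91.9 |
| cedar | 0.625 | 9.0 | 4.3 | 87.7 |
| cedar | 1.04 | 10.1 | 7.6 | 82.3 |
| cedar | 1.67 | 12.0 | 13.4 | 75.2 |
| cedar | 2.08 | 12.1 | 16.9 | 70.9 |
| cedar | 2.50 | 12.7 | 20.3 | 67.7 |
| larch | 0.208 | 1.1 | 1.0 | 98.3 |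
| larch | 0.333 | 1.7 | 0.5 | 98.4 |
| larch | 0.625 | 2.1 | 0.9 | 97.6 |
| larch | 1.25 | 2.4 | 1.9 | 95.9 |
| larch | 2.50 | 2.3 | 3.7 | 93.6 |

(each reading ± 0.3 percentage points)

- what is said of monomer in chains includes idle complex
- the stated concentrations are those of everything mixed, before any reaction; amounts are the same in each set-up
- steps thought possible: free monomer + living end -> monomer in chains + living end; free monomer + initiator -> living end + monomer in chains; initiator + monomer in chains <-> idle complex; initiator + impurity -> spent initiator; monomer in chains + living end -> free monomer + living end; monomer in chains <-> isomer of the product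
- the earlier runs were made in a closed, stirred flask
- the share counts what is present at the end, not what went on to other products

- the set-up with the highest share of monomer in chains in all that became monomer in chains or isomer of the product, at the outlet or at the end ("none" if the first two lie within 2 percentage points) (grey / blue / teal / red / none)
- share of monomer in chains in all that became monomer in chains or isomer of the product, at the outlet or at the end, grey
- share of monomer in chains in all that became monomer in chains or isomer of the product, at the outlet or at the end, blue
- share of monomer in chains in all that became monomer in chains or isomer of the product, at the outlet or at the end, teal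
- share of monomer in chains in all that became monomer in chains or isomer of the product, at the outlet or at the end, red

Grey repeats the charge of birch, and each slice of red's plug flow lives as a closed flask for the same 3.0 d, so both take the last birch reading, a share of 34.0%. For the tanks I need k and k′. Integrating the balance in birch from 1.25 d to 3.00 d, with mean readings standing in for the integrals, gives an isomer growth per unit of chains of 0.625 d⁻¹ at an isomer-to-chains ratio of 1.54, and cedar from 1.04 d to 2.50 d gives 0.763 d⁻¹ at 1.22. Growth is k minus k′ times that ratio, so I read k′ as 0.442 d⁻¹ and k as 1.30 d⁻¹.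

A steady tank also loses isomer by outflow, so with τ the mean residence time, isomer over chains at the outlet is kτ/(1+k′τ). For teal this comes to 1.68, and I call it the tank ratio. The share is then 37.3% in teal, and in blue, with a ratio of 2.36, it is 29.8%.

The weak link is k′, read from two close ratios, so I hold birch's line and move k′ to 0.295 d⁻¹ and to 0.589 d⁻¹, letting k follow. Teal then lies between 36.8% and 37.6%, and blue between 27.4% and 31.4%. Even teal's lower figure exceeds grey by more than the margin, so I commit to teal.

The forecast names teal, with grey 34.3%, blue 30%, teal 38% and red 34.3%, on the same form of ratio but with its own fit of k and k′, and it adds: “Teal is best, but not by much.”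

The flask gives teal, with grey 34.0%, blue 28.2%, teal 37.1% and red 34.0%.

    free monomer + living end → monomer in chains + living end, rate k1*[living end]*[free monomer] (k = 0.230 M⁻¹ h⁻¹)
    free monomer + initiator → living end + monomer in chains (k = 1.80 M⁻¹ h⁻¹)
    initiator + monomer in chains ⇌ idle complex (K = 0.560 M⁻¹, k = 0.310 M⁻¹ h⁻¹)
    initiator + impurity → spent initiator (k = 430 M⁻¹ h⁻¹)
    monomer in chains + living end → free monomer + living end, rate k5*[living end] as long as [monomer in chains] is above zero (k = 0.130 h⁻¹)
    monomer in chains ⇌ isomer of the product (K = 3.40, k = 0.0470 h⁻¹)

Counting the forward rate alone, with the way back left out, monomer in chains has a half-life of 0.61 d for turning into isomer of the product, which is shorter than the 3.0 d of grey. Put into the tank ratio, which I had at 1.68 for teal, the constants give 1.70 there and 2.55 for blue, which is the share of 28.2% that the blue tank shows.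

The runs are calculated on assumed constants; noise was put on by code.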